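**Retrosynthetic overview**
1. Numbering: bicyclo[7.2.0]undecane (caryophyllane) C1–C11 for the 4/9 bicycle; chromene numbering O1'–C8a' for the spiro-dihydropyran/cyclohexenedione part (C2' = C8). The last step is a reagent-controlled 1,2-reduction of a C5 enone (sets 5S).
2. Key disconnection: the dihydropyran is opened at C8–C3' and C4'–C4a', giving a C8 ketone, 4-methylpent-1-ene and syncarpic acid (three-component polar [4+2]).
3. Enabling feature: O1' sits on the quaternary spiro carbon C8 and is the ether oxygen of a vinylogous ester (O1'–C8a'=C4a'–C5'=O). C8 at the carbonyl level plus O1'–C8a'=C4a' is therefore a 2-oxonia diene, and C3'–C4' is a plain terminal alkene.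
4. The C8 ketone is (−)-caryophyllene oxide minus its exocyclic methylene carbon (ozonolysis); the epoxide becomes the (3Z)-4-methyl enone by base isomerisation, oxidation and exo-to-endo double-bond migration. C1 and C9 come from the chiral pool.
5. Ring order: cyclobutane and nine-membered ring from caryophyllene oxide, cyclohexenedione from syncarpic acid, dihydropyran formed last and alone.

Key step: step 6

Remark: syncarpic acid is assumed to be purchasable and to react through its enol tautomer.

**Step 1**
Reactants: 1 (−)-caryophyllene oxide, (1R,4R,5R,9S)-4,5-epoxy-4,11,11-trimethyl-8-methylidenebicyclo[7.2.0]undecane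
Product: 2 (1R,5R,9S)-11,11-dimethyl-4,8-dimethylidenebicyclo[7.2.0]undecan-5-ol
Conditions: LiN(iPr)2 (3 equiv), Et2O, 0 °C to reflux; then H2O
Reagents that add atoms: none
Why: Base-promoted epoxide-to-allylic-alcohol isomerisation, in which the amide removes a proton of the C4 methyl through a cyclic syn transition state while the C4–O bond breaks, so the C5–O bond and its R configuration are untouched (an endocyclic isomer from removal of a C3 proton would converge after steps 2 to 4).

**Step 2**
Reactants: 2 (1R,5R,9S)-11,11-dimethyl-4,8-dimethylidenebicyclo[7.2.0]undecan-5-ol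
Product: 3 (1R,9S)-11,11-dimethyl-4,8-dimethylidenebicyclo[7.2.0]undecan-5-one
Conditions: Dess–Martin periodinane (1.2 equiv), CH2Cl2, 0 °C to rt
Reagents that add atoms: none
Why: Dess–Martin oxidation of the secondary allylic alcohol under neutral conditions should leave both exocyclic alkenes alone; the C5 stereocentre is erased on purpose and is reset in step 7.

**Step 3**
Reactants: 3 (1R,9S)-11,11-dimethyl-4,8-dimethylidenebicyclo[7.2.0]undecan-5-one
Product: 5 (1R,9S)-11,11-dimethyl-4-methylidenebicyclo[7.2.0]undecane-5,8-dione, via spiro ozonide 4 (not isolated)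
Conditions: O3 (about 1 equiv, Sudan red 7B end point), CH2Cl2, −78 °C; then PPh3, −78 °C to rt
Reagents that add atoms: ozone, [O-][O+]=O
Why: Ozonolysis, in which electrophilic ozone should cleave the electron-rich 1,1-dialkyl C8 methylidene well before the electron-poor α-methylene ketone, excising one carbon and unveiling the C8 ketone without creating a stereocentre.

**Step 4**
Reactants: 5 (1R,9S)-11,11-dimethyl-4-methylidenebicyclo[7.2.0]undecane-5,8-dione
Product: 6 (1R,3Z,9S)-4,11,11-trimethylbicyclo[7.2.0]undec-3-ene-5,8-dione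
Conditions: RhCl3·3H2O (5 mol %), EtOH, 75 °C
Reagents that add atoms: none
Why: Rhodium-hydride addition/β-hydride elimination should move the exocyclic double bond of the α-methylene ketone into the ring to give the thermodynamically preferred trisubstituted enone, whose ring-cis (Z) geometry is the unstrained one in a nine-membered ring, while C9 stays in the more stable trans ring fusion.

**Step 5**
Reactants: 7 syncarpic acid (enol form, 5-hydroxy-2,2,6,6-tetramethylcyclohex-4-ene-1,3-dione)
Product: 8 2,2,6,6-tetramethyl-5-(trimethylsilyloxy)cyclohex-4-ene-1,3-dione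
Conditions: (Me3Si)2NH (0.6 equiv), Me3SiCl (2 mol %), CH2Cl2, 40 °C; concentrate
Reagents that add atoms: hexamethyldisilazane, C[Si](C)(C)N[Si](C)(C)C
Why: O-silylation of the vinylogous acid, driven by loss of ammonia, should give a neutral aprotic O-nucleophile for the ketal exchange of step 6.

**Step 6**
Reactants: 6 (1R,3Z,9S)-4,11,11-trimethylbicyclo[7.2.0]undec-3-ene-5,8-dione, 8 2,2,6,6-tetramethyl-5-(trimethylsilyloxy)cyclohex-4-ene-1,3-dione, 9 4-methylpent-1-ene
Product: 12 (1R,3Z,8S,9S,4'S)-4,6',6',8',8',11,11-heptamethyl-4'-(2-methylpropyl)-3',4'-dihydrospiro[bicyclo[7.2.0]undec-3-ene-8,2'-chromene]-5,5',7'(6'H,8'H)-trione, via mixed silyl ketal 10 (not isolated), via 2-oxonia diene triflate 11 (not isolated)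
Conditions: 8 (1.5 equiv), 9 (10 equiv), Me3SiOTf (1.2 equiv), CH2Cl2, −78 to −30 °C; then Et3N
Reagents that add atoms: none
Why: Proposed new method: Me3SiOTf should first exchange the C8 ketone with silyl ether 8 to the mixed silyl ketal 10 and then expel hexamethyldisiloxane to give the 2-oxonia diene 11 (C8=O1'(+)–C8a'=C4a'), which adds the terminal CH2 of 9 at C8 in the Markovnikov sense while the enol-ether carbon C4a' captures the developing secondary cation at C4' and loses its proton; the closest known reaction types are the oxa-Povarov reaction of aryl acetal-derived 2-oxonia dienes with alkenes and the silyl triflate-mediated ketalisation of ketones with silyl ethers, extended here to a ketone-derived oxonia diene whose ene part is a vinylogous ester. The dihydropyran is the only ring closed, by an intermolecular polar (asynchronous) [4+2] annulation whose second bond forms in a 6-endo-trig sense at the enol ether, so that C8–C3' and C4'–C4a' arise in one event. C8 (S) should be set under Felkin–Anh control by the ring-fusion centre C9: the nine-membered ring holds the C9–C1 bond roughly perpendicular to C8=O(+), C10 lies on the oxygen side, and the alkene enters anti to C9–C1 past H9. C4' (S) should be set in a chair-like transition state in which isobutyl and the more branched C9 arm of the spiro ring are both pseudo-equatorial and therefore cis. The step needs the alkene to trap C8 of the saturated ketone only and faster than side reactions: the conjugated C5 carbonyl should not enter silyl ketal exchange at low temperature and its alkene is too electron-poor to attack the cation, proton loss from 11 to a dienyl ether is reversible under the triflic acid formed, and ring closure at C4' is intramolecular and should outrun hydride shifts. C9 should stay trans-fused because that is the thermodynamically preferred ring fusion even if the C8–C9 enol ether forms transiently.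

**Step 7**
Reactants: 12 (1R,3Z,8S,9S,4'S)-4,6',6',8',8',11,11-heptamethyl-4'-(2-methylpropyl)-3',4'-dihydrospiro[bicyclo[7.2.0]undec-3-ene-8,2'-chromene]-5,5',7'(6'H,8'H)-trione
Product: 13 tomentodione P, (1R,3Z,5S,8S,9S,4'S)-5-hydroxy-4,6',6',8',8',11,11-heptamethyl-4'-(2-methylpropyl)-3',4'-dihydrospiro[bicyclo[7.2.0]undec-3-ene-8,2'-chromene]-5',7'(6'H,8'H)-dione
Conditions: (R)-2-methyl-CBS-oxazaborolidine (0.5 equiv), catecholborane (1.5 equiv), toluene, −78 °C; then MeOH, aq. NaOH wash
Reagents that add atoms: none
Why: Corey–Bakshi–Shibata reduction, in which the (R)-oxazaborolidine should bind the C5 enone carbonyl (C7' lies between two quaternary carbons and C5' is a vinylogous ester carbonyl) with the α-methylalkenyl arm as the large group and deliver hydride 1,2 to the face that gives the 5S allylic alcohol.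

**Compound list**
1 | (−)-caryophyllene oxide, (1R,4R,5R,9S)-4,5-epoxy-4,11,11-trimethyl-8-methylidenebicyclo[7.2.0]undecane | C[C@@]12CC[C@@H]3[C@H](CC3(C)C)C(=C)CC[C@H]1O2 | starting material
2 | (1R,5R,9S)-11,11-dimethyl-4,8-dimethylidenebicyclo[7.2.0]undecan-5-ol | C=C1CC[C@@H]2[C@H](CC2(C)C)C(=C)CC[C@H]1O | intermediate
3 | (1R,9S)-11,11-dimethyl-4,8-dimethylidenebicyclo[7.2.0]undecan-5-one | C=C1CC[C@@H]2[C@H](CC2(C)C)C(=C)CCC1=O | intermediate
4 | spiro ozonide (1,2,4-trioxolane at C8) of 3, not isolated, C8 configuration undefined | C=C1CC[C@@H]2[C@H](CC2(C)C)C2(CCC1=O)OCOO2 | intermediate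
5 | (1R,9S)-11,11-dimethyl-4-methylidenebicyclo[7.2.0]undecane-5,8-dione | C=C1CC[C@@H]2[C@H](CC2(C)C)C(=O)CCC1=O | intermediate
6 | (1R,3Z,9S)-4,11,11-trimethylbicyclo[7.2.0]undec-3-ene-5,8-dione | C/C1=C/C[C@@H]2[C@H](CC2(C)C)C(=O)CCC1=O | intermediate
7 | syncarpic acid, enol form, 5-hydroxy-2,2,6,6-tetramethylcyclohex-4-ene-1,3-dione | OC1=CC(=O)C(C)(C)C(=O)C1(C)C | starting material
8 | 2,2,6,6-tetramethyl-5-(trimethylsilyloxy)cyclohex-4-ene-1,3-dione | C[Si](C)(C)OC1=CC(=O)C(C)(C)C(=O)C1(C)C | intermediate
9 | 4-methylpent-1-ene | C=CCC(C)C | starting material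
10 | mixed silyl ketal at C8 of 6 (C8 bears OSiMe3 and the enol oxygen of the syncarpic unit), not isolated, C8 configuration undefined | C/C1=C/C[C@@H]2[C@H](CC2(C)C)C(O[Si](C)(C)C)(OC2=CC(=O)C(C)(C)C(=O)C2(C)C)CCC1=O | intermediate
11 | 2-oxonia diene triflate (C8=O(+)–C8a'=C4a'), not isolated | C/C1=C/C[C@@H]2[C@H](CC2(C)C)C(=[O+]C2=CC(=O)C(C)(C)C(=O)C2(C)C)CCC1=O.[O-]S(=O)(=O)C(F)(F)F | intermediate
12 | (1R,3Z,8S,9S,4'S)-4,6',6',8',8',11,11-heptamethyl-4'-(2-methylpropyl)-3',4'-dihydrospiro[bicyclo[7.2.0]undec-3-ene-8,2'-chromene]-5,5',7'(6'H,8'H)-trione | C/C1=C/C[C@@H]2[C@H](CC2(C)C)[C@]2(CCC1=O)C[C@H](CC(C)C)C1=C(O2)C(C)(C)C(=O)C(C)(C)C1=O | intermediate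
13 | tomentodione P, (1R,3Z,5S,8S,9S,4'S)-5-hydroxy-4,6',6',8',8',11,11-heptamethyl-4'-(2-methylpropyl)-3',4'-dihydrospiro[bicyclo[7.2.0]undec-3-ene-8,2'-chromene]-5',7'(6'H,8'H)-dione | C/C1=C/C[C@@H]2[C@H](CC2(C)C)[C@]2(CC[C@@H]1O)C[C@H](CC(C)C)C1=C(O2)C(C)(C)C(=O)C(C)(C)C1=O | target

**Totals**
Total step count: 7. Longest linear sequence: 6 steps (steps 1, 2, 3, 4, 6, 7).

**Steps most likely to fail**

Step 6 (proposed new method). What may go wrong: the oxonia diene may collapse by proton loss and hydrolysis back to the ketone without being trapped by the weakly nucleophilic alkene; a hydride shift may occur in the developing secondary cation; the alkene may attack the wrong face of C8; the chair preference that sets C4' may be poor; the C5 carbonyl may take part.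

Step 3. What may go wrong: loss of chemoselectivity, with ozone also cleaving the conjugated methylidene, or peroxide-derived over-oxidation. Fallback: it sets out from compound 1, which has a single alkene. Ozonolysis (O3, CH2Cl2, −78 °C; PPh3) gives the epoxy ketone kobusone F1. Cp2TiCl (trivalent titanium, made from Cp2TiCl2 and Mn in THF) should open the epoxide homolytically at C4 and, after β-hydride elimination, give (1R,5R,9S)-5-hydroxy-11,11-dimethyl-4-methylidenebicyclo[7.2.0]undecan-8-one F2, the ketone being tolerated. Dess–Martin oxidation returns to the route at compound 5.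

Step 7. What may go wrong: mismatched pairing of catalyst and substrate leading to poor facial selectivity at C5, or slow competing reduction of the C7' ketone. Fallback: it sets out from compound 12. Luche reduction (NaBH4, CeCl3·7H2O, MeOH, −78 °C) is chemoselective for the enone carbonyl but substrate-controlled. The 5R epimer F3 that it may give beside 13 is inverted by Mitsunobu esterification (4-nitrobenzoic acid, PPh3, DIAD, THF) to the (5S)-4-nitrobenzoate F4. Methanolysis (K2CO3, MeOH) returns to the route at compound 13.

**Further compounds**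
F1 | step 3 | kobusone, (1R,4R,5R,9S)-4,5-epoxy-4,11,11-trimethylbicyclo[7.2.0]undecan-8-one | C[C@@]12CC[C@@H]3[C@H](CC3(C)C)C(=O)CC[C@H]1O2
F2 | step 3 | (1R,5R,9S)-5-hydroxy-11,11-dimethyl-4-methylidenebicyclo[7.2.0]undecan-8-one | C=C1CC[C@@H]2[C@H](CC2(C)C)C(=O)CC[C@H]1O
F3 | step 7 | 5-epi-tomentodione P, the (1R,3Z,5R,8S,9S,4'S) alcohol | C/C1=C/C[C@@H]2[C@H](CC2(C)C)[C@]2(CC[C@H]1O)C[C@H](CC(C)C)C1=C(O2)C(C)(C)C(=O)C(C)(C)C1=O
F4 | step 7 | (5S)-4-nitrobenzoate of tomentodione P | C/C1=C/C[C@@H]2[C@H](CC2(C)C)[C@]2(CC[C@@H]1OC(=O)c3ccc(cc3)[N+](=O)[O-])C[C@H](CC(C)C)C1=C(O2)C(C)(C)C(=O)C(C)(C)C1=O
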